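The runs come from a simulation with made-up constants; the scatter is artificial.

Percent of the substrate charged is the unit here, so flasks with different charges can be read against each other directly.

| flask | substrate | solid partner | remark | time |
|---|---|---|---|---|
| midnight | 0.20 M | 0.48 M | run made earlier |  |
| dawn | 0.80 M | 0.48 M | run made earlier |  |
| summer | 0.40 M | 0.72 M | run made earlier |  |
| flask | 0.40 M | 0.480 M |  | 40 h |

- midnight (time / h: open intermediate / %, target / %): 4.00: 16, 0; 10.0: 32, 0; 20.0: 52, 0; 30.0: 55, 3; 40.0: 55, 2
- dawn (time / h: open intermediate / %, target / %): 4.00: 14, 0; 10.0: 27, 0; 20.0: 37, 0; 30.0: 32, 1; 40.0: 32, 2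
- summer (time / h: open intermediate / %, target / %): 4.00: 11, 2; 10.0: 31, 0; 20.0: 42, 0; 30.0: 47, 3; 40.0: 41, 2

(readings scatter by 2 percentage points)

- solid partner is a solid; its amount is given per volume of the solution
- at the start none of the solid partner is in solution

- amount of open intermediate in percent of the substrate charged, at 8.0 h, 20 h and 40 h

Which given number has to be known well? The substrate charge does: going from 0.20 M in the midnight run to 0.80 M in the dawn run, both at the flask's solid partner, moves the open intermediate at 40.0 h from 55% to 32%.

The flask's charge is the geometric mean of those two, 0.400 M. That suggests my own reckoning, the middle-charge rule: with the solid partner charged alike in the three, the flask's share M at any one time is taken as the geometric mean of the midnight and dawn shares. At 20 h this gives 43.9%, and at 40 h it gives 42.0%.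

The solid partner comes next. The summer run, with 0.72 M of solid partner at the flask's substrate charge, read 41% at 40.0 h, a gap of 1.00 percentage point from M beside a scatter of 2 points.

Time comes last. M goes from 15.0% at 4.00 h to 29.4% at 10.0 h, but from 43.9% to 42.0% between 20 h and 40 h, so the reading time counts early on. Read on a straight line, 8.0 h gives 24.6%.

The forecast says 25%, 42% and 44%, holding that “The solid difference shouldn't matter”. Its share still rises after 20 h, where mine falls.

The flask gives 26.3%, 42.6% and 44.7%, so the forecast stands within its margin.

    substrate → open intermediate (k = 0.0450 h⁻¹)
    fresh partner → second intermediate (k = 0.200 h⁻¹)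
    open intermediate + second intermediate → target (k = 0.0330 M⁻¹ h⁻¹)
    2 open intermediate → homo product (k = 0.0180 M⁻¹ h⁻¹)
    substrate + open intermediate → side product (k = 0.0860 M⁻¹ h⁻¹)
    solid partner ⇌ fresh partner, rate k6*(cs6 - [fresh partner]) while solid is left; crystals form when [fresh partner] > cs6 (solubility = 0.310 M, k = 0.0180 h⁻¹)

The plateau of the forecast does not last in this flask, which holds 0.652% open intermediate at 400 h. At 20 h the flask stands 1.3 points below M. Turned round, the rule takes this flask's 42.6% and the midnight run's 52% and gives the dawn run 34.9% at 20.0 h, where that run read 37%.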